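The route builds naphthalene ring C (C1–C4 with C4a/C8a; C1 bonded to isoquinoline C5) last, onto a preformed ring D. The feature exploited is the C4 oxygen of ring C lying peri to the C5 methoxy of ring D. It maps onto the lactone carbonyl of a 7-methoxy-5-methylphthalide whose C3 carries the tetrahydroisoquinolin-5-yl group. In one operation the phthalide anion adds to methyl acrylate (C1–C2 bond), the ester enolate closes onto the lactone carbonyl (C3–C4 bond) and dehydration aromatizes ring C, so the crowded biaryl junction arises from ring construction instead of cross-coupling. The precursor is the N-Boc (3S)-6,8-dimethoxy-3-methyltetrahydroisoquinoline bearing that phthalide at C5.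

Key step: step 8

Remark 1: the target SMILES defines only C3 (S); the hindered C5–C1 biaryl axis is undefined there and is not controlled here, so compounds 20–24 may be mixtures of rotamers about that bond.
Remark 2: in the substituent name 3-oxo-1,3-dihydro-2-benzofuran-1-yl the methoxy next to the lactone carbonyl takes locant 4 and the methyl locant 6 (C7 and C5 in phthalide numbering); compound 16 is named accordingly.
Remark 3: aziridine 2, the N-Boc aziridine of L-alaninol, is taken as a purchasable building block.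

Step 1
Reactants: 1 1-bromo-3,5-dimethoxybenzene; 2 tert-butyl (2S)-2-methylaziridine-1-carboxylate
Product: 4 tert-butyl N-[(2S)-1-(3,5-dimethoxyphenyl)propan-2-yl]carbamate, via arylmagnesium bromide 3 (not isolated)
Conditions: Mg, THF, 50 °C; then CuBr·SMe2 (10 mol %), 2, THF, −30 to 0 °C; H2O quench
Reagents that add atoms: none
Why: Copper-catalysed Grignard opening of the carbamate-activated aziridine is an SN2 attack at the unsubstituted CH2, so the C–N stereocentre of 2 is untouched and becomes the (S)-configured C3 of the target.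

Step 2
Reactants: 4 tert-butyl N-[(2S)-1-(3,5-dimethoxyphenyl)propan-2-yl]carbamate
Product: 6 (3S)-6,8-dimethoxy-3-methyl-1,2,3,4-tetrahydroisoquinoline, via amine hydrochloride 5 (not isolated)
Conditions: HCl (4 M in dioxane), rt; evaporate; 37% aq. HCHO (1.1 equiv), MeOH/H2O, 60 °C; aq. NaOH work-up
Reagents that add atoms: formaldehyde, C=O
Why: Carbamate acidolysis followed by Pictet–Spengler cyclization should close the nitrogen ring at a site ortho to the side chain and para to a methoxy group (both ortho sites are equivalent), giving the 6,8-dimethoxy pattern without touching the stereocentre.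

Step 3
Reactants: 6 (3S)-6,8-dimethoxy-3-methyl-1,2,3,4-tetrahydroisoquinoline
Product: 7 tert-butyl (3S)-6,8-dimethoxy-3-methyl-3,4-dihydroisoquinoline-2(1H)-carboxylate
Conditions: Boc2O, Et3N, CH2Cl2, rt
Reagents that add atoms: di-tert-butyl dicarbonate, CC(C)(C)OC(=O)OC(=O)OC(C)(C)C
Why: Carbamate formation (Boc protection) removes the N–H before the organolithium steps and installs a group that is cleaved cleanly by acid at the end.

Step 4
Reactants: 7 tert-butyl (3S)-6,8-dimethoxy-3-methyl-3,4-dihydroisoquinoline-2(1H)-carboxylate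
Product: 8 tert-butyl (3S)-5-bromo-6,8-dimethoxy-3-methyl-3,4-dihydroisoquinoline-2(1H)-carboxylate
Conditions: NBS (1.0 equiv), MeCN, 0 °C, dark
Reagents that add atoms: N-bromosuccinimide, O=C1CCC(=O)N1Br
Why: Electrophilic aromatic bromination should go to C5, para to the C8 methoxy and ortho to the C6 methoxy, rather than to C7 between the two methoxy groups, as 1,3-dimethoxyarenes brominate at their 4-position.

Step 5
Reactants: 8 tert-butyl (3S)-5-bromo-6,8-dimethoxy-3-methyl-3,4-dihydroisoquinoline-2(1H)-carboxylate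
Product: 10 tert-butyl (3S)-5-formyl-6,8-dimethoxy-3-methyl-3,4-dihydroisoquinoline-2(1H)-carboxylate, via aryllithium 9 (not isolated)
Conditions: n-BuLi (1.05 equiv), THF, −78 °C, 10 min; DMF, −78 to 0 °C; H2O quench
Reagents that add atoms: N,N-dimethylformamide, CN(C)C=O
Why: Bromine–lithium exchange at −78 °C is far faster than deprotonation beside the carbamate nitrogen, and Bouveault-type formylation of the aryllithium with DMF installs the C5 aldehyde.

Step 6
Reactants: 11 2-methoxy-4-methylbenzoic acid
Product: 13 N,N-diethyl-2-methoxy-4-methylbenzamide, via acid chloride 12 (not isolated)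
Conditions: SOCl2, DMF (cat.), PhMe, 70 °C; evaporate; Et2NH, Et3N, CH2Cl2, 0 °C to rt
Reagents that add atoms: diethylamine, CCNCC
Why: Acid chloride formation and amine acylation give the tertiary amide that directs the ortho-lithiation of the next step.

Step 7
Reactants: 13 N,N-diethyl-2-methoxy-4-methylbenzamide; 10 tert-butyl (3S)-5-formyl-6,8-dimethoxy-3-methyl-3,4-dihydroisoquinoline-2(1H)-carboxylate
Product: 16 tert-butyl (3S)-6,8-dimethoxy-5-(4-methoxy-6-methyl-3-oxo-1,3-dihydro-2-benzofuran-1-yl)-3-methyl-3,4-dihydroisoquinoline-2(1H)-carboxylate, via ortho-lithiated amide 14 (not isolated), via hydroxy amide 15 (not isolated)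
Conditions: 13 (1.3 equiv), s-BuLi (1.25 equiv), TMEDA, THF, −78 °C; 10, −78 to −20 °C; H2O quench; crude 15: AcOH, PhMe, 80 °C
Reagents that add atoms: none
Why: Amide-directed ortho-metalation lithiates the only position ortho to the amide (the amide outranks methoxy, and the para methyl is not laterally lithiated under kinetic conditions), the aryllithium adds to aldehyde 10, and the electron-rich diaryl carbinol lactonizes under weak acid with loss of diethylamine; the new phthalide carbon forms as both epimers, which is irrelevant because step 8 deprotonates it.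

Step 8
Reactants: 16 tert-butyl (3S)-6,8-dimethoxy-5-(4-methoxy-6-methyl-3-oxo-1,3-dihydro-2-benzofuran-1-yl)-3-methyl-3,4-dihydroisoquinoline-2(1H)-carboxylate; 17 methyl acrylate
Product: 20 tert-butyl (3S)-5-[4-hydroxy-5-methoxy-3-(methoxycarbonyl)-7-methylnaphthalen-1-yl]-6,8-dimethoxy-3-methyl-3,4-dihydroisoquinoline-2(1H)-carboxylate, via Michael adduct enolate 18 (not isolated), via hydroxy keto ester 19 (not isolated)
Conditions: LiN(i-Pr)2 (1.1 equiv), THF, −78 °C; 17 (1.2 equiv, slow addition), −78 °C to rt; AcOH quench; then TsOH·H2O (10 mol %), PhMe, 50 °C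
Reagents that add atoms: none
Why: The amide base removes the phthalide C3–H (doubly benzylic and oxygen-bearing), the stabilized anion adds to 17 in conjugate fashion to form the naphthalene C1–C2 bond and a quaternary carbon, the ester enolate 18 attacks the lactone carbonyl to form the C3–C4 bond with release of the tertiary alkoxide (19), and catalytic acid ionizes that diaryl carbinol so that loss of water and enolization aromatize ring C. The closest known reaction type is the Michael–Dieckmann annulation of phthalide anions with acrylates to 1-hydroxy-2-naphthoates, the Hauser–Kraus annulation without a leaving group on the phthalide. Ring C closes by 6-exo-trig attack of the enolate carbon on the lactone C=O. No stereocentre is created permanently: the centres formed in 18 and 19 are erased on aromatization, C3 of the isoquinoline is remote and untouched, and the new biaryl axis is not controlled. The step needs conjugate addition of a hindered tertiary carbanion to win over proton transfer and acrylate oligomerization, and deprotonation at the phthalide instead of at C1 beside the carbamate; the delocalized anion, low temperature and slow addition of a small excess of 17 favour the first, and the much higher acidity of the phthalide C–H towards an amide base secures the second. Regiochemistry is not in question because the anion site and the lactone carbonyl fix both new bonds.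

Step 9
Reactants: 20 tert-butyl (3S)-5-[4-hydroxy-5-methoxy-3-(methoxycarbonyl)-7-methylnaphthalen-1-yl]-6,8-dimethoxy-3-methyl-3,4-dihydroisoquinoline-2(1H)-carboxylate
Product: 21 tert-butyl (3S)-5-[4,5-dimethoxy-3-(methoxycarbonyl)-7-methylnaphthalen-1-yl]-6,8-dimethoxy-3-methyl-3,4-dihydroisoquinoline-2(1H)-carboxylate
Conditions: MeI, K2CO3, DMF, 50 °C
Reagents that add atoms: iodomethane, CI
Why: Williamson O-methylation of the hydrogen-bonded naphthol should proceed under mild heating, and no N–H or other acidic site competes.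

Step 10
Reactants: 21 tert-butyl (3S)-5-[4,5-dimethoxy-3-(methoxycarbonyl)-7-methylnaphthalen-1-yl]-6,8-dimethoxy-3-methyl-3,4-dihydroisoquinoline-2(1H)-carboxylate
Product: 22 4-[(3S)-2-(tert-butoxycarbonyl)-6,8-dimethoxy-3-methyl-1,2,3,4-tetrahydroisoquinolin-5-yl]-1,8-dimethoxy-6-methylnaphthalene-2-carboxylic acid
Conditions: LiOH, THF/MeOH/H2O, 60 °C; then 1 M HCl to pH 4, 0 °C
Reagents that add atoms: lithium hydroxide, [Li+].[OH-]
Why: Saponification of the aryl methyl ester by acyl substitution leaves the carbamate and the aryl ethers intact, and the mild acidification spares the Boc group.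

Step 11
Reactants: 22 4-[(3S)-2-(tert-butoxycarbonyl)-6,8-dimethoxy-3-methyl-1,2,3,4-tetrahydroisoquinolin-5-yl]-1,8-dimethoxy-6-methylnaphthalene-2-carboxylic acid
Product: 23 tert-butyl (3S)-5-(4,5-dimethoxy-7-methylnaphthalen-1-yl)-6,8-dimethoxy-3-methyl-3,4-dihydroisoquinoline-2(1H)-carboxylate
Conditions: Ag2CO3 (10 mol %), AcOH (5 mol %), DMSO, 120 °C
Reagents that add atoms: none
Why: Silver-catalysed protodecarboxylation is favoured by an ortho substituent such as the C4 methoxy, the arylsilver intermediate being protonated by acetic acid, and any thermal loss of Boc would be harmless because step 12 removes it.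

Step 12
Reactants: 23 tert-butyl (3S)-5-(4,5-dimethoxy-7-methylnaphthalen-1-yl)-6,8-dimethoxy-3-methyl-3,4-dihydroisoquinoline-2(1H)-carboxylate
Product: 24 (3S)-5-(4,5-dimethoxy-7-methylnaphthalen-1-yl)-6,8-dimethoxy-3-methyl-1,2,3,4-tetrahydroisoquinoline
Conditions: HCl (4 M in dioxane), CH2Cl2, 0 °C to rt; aq. NaOH work-up
Reagents that add atoms: none
Why: Acidolysis of the tert-butyl carbamate frees the secondary amine without affecting the aryl methyl ethers or the C3 stereocentre, and chloride as counter-ion limits Friedel–Crafts tert-butylation of the electron-rich rings.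

Compound list
1 | 1-bromo-3,5-dimethoxybenzene | COc1cc(Br)cc(OC)c1 | starting material
2 | tert-butyl (2S)-2-methylaziridine-1-carboxylate | C[C@H]1CN1C(=O)OC(C)(C)C | starting material
3 | (3,5-dimethoxyphenyl)magnesium bromide | COc1cc(OC)cc([Mg]Br)c1 | intermediate
4 | tert-butyl N-[(2S)-1-(3,5-dimethoxyphenyl)propan-2-yl]carbamate | COc1cc(C[C@H](C)NC(=O)OC(C)(C)C)cc(OC)c1 | intermediate
5 | (2S)-1-(3,5-dimethoxyphenyl)propan-2-amine (present as its hydrochloride) | COc1cc(C[C@H](C)N)cc(OC)c1 | intermediate
6 | (3S)-6,8-dimethoxy-3-methyl-1,2,3,4-tetrahydroisoquinoline | COc1cc(OC)cc2c1CN[C@@H](C)C2 | intermediate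
7 | tert-butyl (3S)-6,8-dimethoxy-3-methyl-3,4-dihydroisoquinoline-2(1H)-carboxylate | COc1cc(OC)cc2c1CN(C(=O)OC(C)(C)C)[C@@H](C)C2 | intermediate
8 | tert-butyl (3S)-5-bromo-6,8-dimethoxy-3-methyl-3,4-dihydroisoquinoline-2(1H)-carboxylate | COc1cc(OC)c(Br)c2c1CN(C(=O)OC(C)(C)C)[C@@H](C)C2 | intermediate
9 | tert-butyl (3S)-5-lithio-6,8-dimethoxy-3-methyl-3,4-dihydroisoquinoline-2(1H)-carboxylate | [Li]c1c(OC)cc(OC)c2c1C[C@H](C)N(C(=O)OC(C)(C)C)C2 | intermediate
10 | tert-butyl (3S)-5-formyl-6,8-dimethoxy-3-methyl-3,4-dihydroisoquinoline-2(1H)-carboxylate | COc1cc(OC)c(C=O)c2c1CN(C(=O)OC(C)(C)C)[C@@H](C)C2 | intermediate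
11 | 2-methoxy-4-methylbenzoic acid | COc1cc(C)ccc1C(=O)O | starting material
12 | 2-methoxy-4-methylbenzoyl chloride | COc1cc(C)ccc1C(=O)Cl | intermediate
13 | N,N-diethyl-2-methoxy-4-methylbenzamide | CCN(CC)C(=O)c1ccc(C)cc1OC | intermediate
14 | N,N-diethyl-2-lithio-6-methoxy-4-methylbenzamide | CCN(CC)C(=O)c1c([Li])cc(C)cc1OC | intermediate
15 | tert-butyl (3S)-5-{[2-(diethylcarbamoyl)-3-methoxy-5-methylphenyl](hydroxy)methyl}-6,8-dimethoxy-3-methyl-3,4-dihydroisoquinoline-2(1H)-carboxylate (both carbinol epimers) | CCN(CC)C(=O)c1c(OC)cc(C)cc1C(O)c1c(OC)cc(OC)c2c1C[C@H](C)N(C(=O)OC(C)(C)C)C2 | intermediate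
16 | tert-butyl (3S)-6,8-dimethoxy-5-(4-methoxy-6-methyl-3-oxo-1,3-dihydro-2-benzofuran-1-yl)-3-methyl-3,4-dihydroisoquinoline-2(1H)-carboxylate (a 3-aryl-7-methoxy-5-methylphthalide, both epimers at the phthalide carbon) | COc1cc(C)cc2c1C(=O)OC2c1c(OC)cc(OC)c2c1C[C@H](C)N(C(=O)OC(C)(C)C)C2 | intermediate
17 | methyl acrylate | C=CC(=O)OC | starting material
18 | tert-butyl (3S)-6,8-dimethoxy-5-[4-methoxy-1-(3-methoxy-3-oxopropyl)-6-methyl-3-oxo-1,3-dihydro-2-benzofuran-1-yl]-3-methyl-3,4-dihydroisoquinoline-2(1H)-carboxylate (formed as its lithium ester enolate, drawn as the neutral ester) | COC(=O)CCC1(OC(=O)c2c(OC)cc(C)cc21)c1c(OC)cc(OC)c2c1C[C@H](C)N(C(=O)OC(C)(C)C)C2 | intermediate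
19 | tert-butyl (3S)-5-[1-hydroxy-5-methoxy-3-(methoxycarbonyl)-7-methyl-4-oxo-1,2,3,4-tetrahydronaphthalen-1-yl]-6,8-dimethoxy-3-methyl-3,4-dihydroisoquinoline-2(1H)-carboxylate (keto form, ring stereocentres undefined) | COC(=O)C1CC(O)(c2c(OC)cc(OC)c3c2C[C@H](C)N(C(=O)OC(C)(C)C)C3)c2cc(C)cc(OC)c2C1=O | intermediate
20 | tert-butyl (3S)-5-[4-hydroxy-5-methoxy-3-(methoxycarbonyl)-7-methylnaphthalen-1-yl]-6,8-dimethoxy-3-methyl-3,4-dihydroisoquinoline-2(1H)-carboxylate | COC(=O)c1cc(-c2c(OC)cc(OC)c3c2C[C@H](C)N(C(=O)OC(C)(C)C)C3)c2cc(C)cc(OC)c2c1O | intermediate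
21 | tert-butyl (3S)-5-[4,5-dimethoxy-3-(methoxycarbonyl)-7-methylnaphthalen-1-yl]-6,8-dimethoxy-3-methyl-3,4-dihydroisoquinoline-2(1H)-carboxylate | COC(=O)c1cc(-c2c(OC)cc(OC)c3c2C[C@H](C)N(C(=O)OC(C)(C)C)C3)c2cc(C)cc(OC)c2c1OC | intermediate
22 | 4-[(3S)-2-(tert-butoxycarbonyl)-6,8-dimethoxy-3-methyl-1,2,3,4-tetrahydroisoquinolin-5-yl]-1,8-dimethoxy-6-methylnaphthalene-2-carboxylic acid | OC(=O)c1cc(-c2c(OC)cc(OC)c3c2C[C@H](C)N(C(=O)OC(C)(C)C)C3)c2cc(C)cc(OC)c2c1OC | intermediate
23 | tert-butyl (3S)-5-(4,5-dimethoxy-7-methylnaphthalen-1-yl)-6,8-dimethoxy-3-methyl-3,4-dihydroisoquinoline-2(1H)-carboxylate | COc1cc(OC)c(-c2ccc(OC)c3c(OC)cc(C)cc23)c2c1CN(C(=O)OC(C)(C)C)[C@@H](C)C2 | intermediate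
24 | (3S)-5-(4,5-dimethoxy-7-methylnaphthalen-1-yl)-6,8-dimethoxy-3-methyl-1,2,3,4-tetrahydroisoquinoline | COc1cc(OC)c(-c2ccc(OC)c3c(OC)cc(C)cc23)c2c1CN[C@@H](C)C2 | target

Total step count: 12. Longest linear sequence: 11 steps (steps 1–5 and 7–12; step 6 is a one-step side branch).

Steps most likely to fail

Step 8. Conjugate addition of the crowded tertiary carbanion may be outrun by proton transfer or by anionic oligomerization of the acrylate. The fallback makes the same two bonds through a neutral diene and sets out from 16. LiN(SiMe3)2 and TBSCl (THF, −78 °C) should give the 1-(tert-butyldimethylsilyloxy)-3-arylisobenzofuran F1, which is not isolated. It should undergo Diels–Alder cycloaddition with 17 (−78 °C to rt) to the oxygen-bridged cycloadduct F2, the siloxy-bearing terminus bonding to the acrylate α-carbon so that the ester sits next to the former lactone carbon. TsOH·H2O in wet THF then cleaves the bridging silyl ketal to 19 and dehydrates it, so the fallback comes back to the route at 20.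

Step 7. Lactonization of the hindered hydroxy amide may stall under acid mild enough for the carbamate, while stronger acid would cleave the carbamate. The fallback reverses the roles of the partners and closes the lactone under basic conditions; it sets out from 11 and 8. Acid 11 is ortho-lithiated as its lithium carboxylate (s-BuLi, TMEDA, THF, −78 °C; metalation ortho to the carboxylate) and formylated with DMF to give 3-hydroxy-7-methoxy-5-methyl-2-benzofuran-1(3H)-one F3. MeI and K2CO3 in DMF open this to methyl 2-formyl-6-methoxy-4-methylbenzoate F4. Aryllithium 9, generated from 8 as in step 5, adds to the aldehyde of F4 at −78 °C and the alkoxide closes onto the neighbouring ester on warming, which comes back to the route at 16.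

Step 11. Extrusion of CO2 from the electron-rich, ortho-substituted naphthoate may be slow, or the silver may be sequestered by amine liberated through thermal carbamate loss. The fallback removes the carbon as carbon monoxide and sets out from 21. LiBH4 (THF, 50 °C) reduces the ester to the hydroxymethyl compound F5, MnO2 (CH2Cl2, rt) oxidizes it to the naphthaldehyde F6, and Tsuji–Wilkinson decarbonylation with stoichiometric RhCl(PPh3)3 (PhMe, reflux) comes back to the route at 23.

Further compounds
F1 | step 8 | tert-butyl (3S)-5-[3-(tert-butyldimethylsilyloxy)-4-methoxy-6-methyl-2-benzofuran-1-yl]-6,8-dimethoxy-3-methyl-3,4-dihydroisoquinoline-2(1H)-carboxylate | CC(C)(C)[Si](C)(C)OC1=C2C(OC)=CC(C)=CC2=C(O1)c1c(OC)cc(OC)c2c1C[C@H](C)N(C(=O)OC(C)(C)C)C2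
F2 | step 8 | tert-butyl (3S)-5-[4-(tert-butyldimethylsilyloxy)-5-methoxy-3-(methoxycarbonyl)-7-methyl-1,2,3,4-tetrahydro-1,4-epoxynaphthalen-1-yl]-6,8-dimethoxy-3-methyl-3,4-dihydroisoquinoline-2(1H)-carboxylate | COC(=O)C1CC2(OC1(O[Si](C)(C)C(C)(C)C)c1c(OC)cc(C)cc12)c1c(OC)cc(OC)c2c1C[C@H](C)N(C(=O)OC(C)(C)C)C2
F3 | step 7 | 3-hydroxy-7-methoxy-5-methyl-2-benzofuran-1(3H)-one | COc1cc(C)cc2c1C(=O)OC2O
F4 | step 7 | methyl 2-formyl-6-methoxy-4-methylbenzoate | COC(=O)c1c(OC)cc(C)cc1C=O
F5 | step 11 | tert-butyl (3S)-5-[3-(hydroxymethyl)-4,5-dimethoxy-7-methylnaphthalen-1-yl]-6,8-dimethoxy-3-methyl-3,4-dihydroisoquinoline-2(1H)-carboxylate | OCc1cc(-c2c(OC)cc(OC)c3c2C[C@H](C)N(C(=O)OC(C)(C)C)C3)c2cc(C)cc(OC)c2c1OC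
F6 | step 11 | tert-butyl (3S)-5-(3-formyl-4,5-dimethoxy-7-methylnaphthalen-1-yl)-6,8-dimethoxy-3-methyl-3,4-dihydroisoquinoline-2(1H)-carboxylate | O=Cc1cc(-c2c(OC)cc(OC)c3c2C[C@H](C)N(C(=O)OC(C)(C)C)C3)c2cc(C)cc(OC)c2c1OC
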